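**Retrosynthetic overview**

1. Gericudranin D (20) comes from hexabenzyl dihydroflavonol 19 by global hydrogenolysis. The C4 ketone of 19 comes from a C4 methyl ether by hydrolysis and alcohol oxidation, after the O3 acetate of cycloadduct 15 has been exchanged for a benzyl ether.
2. The strategy rests on ring C (O1–C2–C3–C4–C4a–C8a). O1–C8a–C4a–C4 is a four-atom heterodiene and C2–C3 is an oxygenated styrene unit, so O1–C2 and C3–C4 are cut in one oxa-[4+2] that also sets C2 and C3.
3. The heterodiene is the methoxy ortho-quinone methide 14, made in the flask from salicylaldehyde 5 and trimethyl orthoformate. The 2π partner is the E-enol acetate 11.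
4. Aldehyde 5 comes from 2,4,6-trihydroxybenzaldehyde by twofold C-hydroxybenzylation at C3/C5 and fourfold O-benzylation that spares the chelated phenol. Enol acetate 11 comes from 4-benzyloxybenzaldehyde by Doebner condensation, bromodecarboxylation and copper-mediated acetoxylation.
5. Ring order: ring A, ring B and the two pendant aryl rings are bought; ring C is the only ring formed (step 6).

Key step: step 6

Assumption: the facial bias of the chiral acid in step 6 cannot be assigned in advance for this quinone methide; the enantiomer of the acid is chosen after a first run so that the (2R,3S) series is formed.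

**Route**

Step 1
Reactants: 1 2,4,6-trihydroxybenzaldehyde; 2 4-hydroxybenzyl alcohol (2.3 equiv)
Product: 4 2,4,6-trihydroxy-3,5-bis(4-hydroxybenzyl)benzaldehyde, via mono(4-hydroxybenzyl) aldehyde 3 (not isolated)
Conditions: TsOH·H2O (10 mol%), 1,4-dioxane, 60 °C, 2 added over 3 h
Reagents that add atoms: none
Why: Friedel–Crafts-type C-benzylation in which acid turns 2 into the para-hydroxybenzyl cation (protonated para-quinone methide), which the acylphloroglucinol ring should capture at its only two free positions C3 and C5; no stereocentre is formed.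

Step 2
Reactants: 4 2,4,6-trihydroxy-3,5-bis(4-hydroxybenzyl)benzaldehyde
Product: 5 4,6-bis(benzyloxy)-3,5-bis[4-(benzyloxy)benzyl]-2-hydroxybenzaldehyde
Conditions: BnBr (4.1 equiv), K2CO3 (4.5 equiv), DMF, 0 °C → rt
Reagents that add atoms: benzyl bromide, BrCc1ccccc1
Why: Williamson etherification in which the acidic 4-OH, the two side-chain phenols and one of the two equivalent ortho hydroxyls should react, while the last ortho hydroxyl is held in a hydrogen bond to the aldehyde carbonyl and stays free (chelation-controlled partial alkylation of a 2,4,6-trihydroxyaryl carbonyl compound).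

Step 3
Reactants: 6 4-benzyloxybenzaldehyde; 7 malonic acid
Product: 9 (E)-4-benzyloxycinnamic acid, via benzylidenemalonic acid 8 (not isolated)
Conditions: pyridine, piperidine (cat.), 100 °C
Reagents that add atoms: none
Why: Knoevenagel–Doebner condensation, in which decarboxylation of the alkylidene malonic acid should give the E-configured cinnamic acid.

Step 4
Reactants: 9 (E)-4-benzyloxycinnamic acid
Product: 10 (E)-1-(benzyloxy)-4-(2-bromovinyl)benzene
Conditions: NBS (1.05 equiv), Et3N (10 mol%), CH2Cl2, rt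
Reagents that add atoms: N-bromosuccinimide, O=C1CCC(=O)N1Br
Why: catalytic Hunsdiecker-type bromodecarboxylation, in which bromination of the electron-rich alkene, carboxylate participation and loss of CO2 should deliver the E-vinyl bromide.

Step 5
Reactants: 10 (E)-1-(benzyloxy)-4-(2-bromovinyl)benzene
Product: 11 (E)-2-[4-(benzyloxy)phenyl]vinyl acetate
Conditions: CuOAc (monovalent copper, 2 equiv), pyridine, 110 °C, N2
Reagents that add atoms: copper acetate CuOAc (monovalent copper), CC(=O)[O-].[Cu+]
Why: copper-mediated vinylic substitution (Ullmann-type C–O coupling of a vinyl halide with a carboxylate), which runs through oxidative addition and reductive elimination at copper with retention of alkene geometry, so the E-bromide should give the E-enol acetate.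

Step 6
Reactants: 5 4,6-bis(benzyloxy)-3,5-bis[4-(benzyloxy)benzyl]-2-hydroxybenzaldehyde; 11 (E)-2-[4-(benzyloxy)phenyl]vinyl acetate (2 equiv); 12 trimethyl orthoformate (3 equiv)
Product: 15 (2R,3S)-3-acetoxy-4-methoxyflavan cycloadduct (2,3-trans; both C4 epimers), via dimethyl acetal 13 (not isolated), via methoxy ortho-quinone methide 14 (not isolated)
Conditions: 3,3'-bis(2,4,6-triisopropylphenyl)-1,1'-binaphthyl-2,2'-diyl N-triflylphosphoramide (10 mol%, the enantiomer that gives 2R,3S), CH2Cl2, 4 Å MS, −20 °C → rt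
Reagents that add atoms: none
Why: Proposed new method: the acid and 12 convert 5 into acetal 13, which loses methanol through the free ortho phenol to give the methoxy-substituted ortho-quinone methide 14 (ion-paired in its O-protonated oxocarbenium form with the chiral phosphoramide anion), and 11 adds in an asynchronous inverse-demand oxa-[4+2] in which C3–C4 forms first and the charge growing at C2 is carried by the 4-benzyloxyphenyl group before O1–C2 closes; the closest known reaction type is the Brønsted-acid-catalysed chroman synthesis from salicylaldehydes, trimethyl orthoformate and styrenes together with chiral-acid-catalysed ortho-quinone methide/styrene cycloadditions, and the new element is the β-acetoxystyrene as 2π partner. Ring C (O1–C2–C3–C4–C4a–C8a) is closed as a six-membered pyran in the [4+2] mode, the bonds O1–C2 and C3–C4 joining the heterodiene O1–C8a–C4a–C4 to the C2=C3 unit. The C2/C3 relative configuration should follow from suprafacial transfer of the E geometry of 11 (and, if the addition is stepwise, from the diequatorial preference at ring closure), giving 2,3-trans; the absolute configuration (2R,3S) is to be set by the chiral anion, which is hydrogen-bonded to the quinone methide oxygen and shields one face of C4; C4 forms as a mixture and loses its stereochemistry later. The step needs regioselectivity, the acetoxy-bearing carbon bonding to C4, and this is secured because the para-alkoxyphenyl group stabilises positive charge far better than the acylated enol oxygen, so the benzylic carbon becomes C2. It also needs cycloaddition to outrun acid methanolysis of the enol ester, which excess 12 as water scavenger, low temperature and a sub-stoichiometric acid should secure.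

Step 7
Reactants: 15 (2R,3S)-3-acetoxy-4-methoxyflavan cycloadduct
Product: 16 (2R,3S)-5,7-bis(benzyloxy)-6,8-bis[4-(benzyloxy)benzyl]-2-[4-(benzyloxy)phenyl]-4-methoxychroman-3-ol (C4 epimers)
Conditions: K2CO3 (20 mol%), MeOH/THF 1:1, rt
Reagents that add atoms: none
Why: Zemplén-type transesterification that removes the ester before C4 is ionised, so that neither acyl participation nor O3→O4 acyl migration can occur later; C2 and C3 are not epimerisable because no carbonyl is present yet.

Step 8
Reactants: 16 (2R,3S)-4-methoxychroman-3-ol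
Product: 17 (2R,3S)-3,5,7-tris(benzyloxy)-6,8-bis[4-(benzyloxy)benzyl]-2-[4-(benzyloxy)phenyl]-4-methoxychroman (C4 epimers)
Conditions: NaH (1.5 equiv), BnBr (1.3 equiv), Bu4NI (cat.), THF/DMF, 0 °C → rt
Reagents that add atoms: benzyl bromide, BrCc1ccccc1
Why: Williamson etherification of the secondary alkoxide, installing at O3 a non-migrating group that leaves in the final hydrogenolysis; no stereocentre is touched.

Step 9
Reactants: 17 (2R,3S)-3-benzyloxy-4-methoxychroman
Product: 18 (2R,3S)-3,5,7-tris(benzyloxy)-6,8-bis[4-(benzyloxy)benzyl]-2-[4-(benzyloxy)phenyl]chroman-4-ol (C4 epimers)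
Conditions: TsOH·H2O (10 mol%), THF/H2O 4:1, 40 °C
Reagents that add atoms: water, O
Why: SN1 hydrolysis of a benzylic methyl ether through the C4 cation stabilised by O1 and the 5- and 7-alkoxy groups, driven by the excess of water; the C4 configuration is irrelevant and the O3 benzyl ether cannot migrate.

Step 10
Reactants: 18 (2R,3S)-chroman-4-ol
Product: 19 (2R,3R)-3,5,7-tris(benzyloxy)-6,8-bis[4-(benzyloxy)benzyl]-2-[4-(benzyloxy)phenyl]chroman-4-one
Conditions: Dess–Martin periodinane (1.3 equiv), pyridine (3 equiv), CH2Cl2, 0 °C → rt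
Reagents that add atoms: none
Why: Dess–Martin oxidation of the secondary benzylic alcohol by ligand exchange at iodine, which should leave the diarylmethane methylenes at C6 and C8 untouched and, being buffered, should not epimerise C3 (the descriptor changes to 3R only because C4 now outranks C2).

Step 11
Reactants: 19 (2R,3R)-hexabenzyl dihydroflavonol
Product: 20 gericudranin D
Conditions: H2 (1 atm), Pd(OH)2/C, THF/MeOH 1:1, rt
Reagents that add atoms: none
Why: catalytic hydrogenolysis of the five aryl benzyl ethers and the O3 benzyl ether under neutral conditions, which should spare the chelated C4 ketone and the C2 and C3 stereocentres when stopped at full debenzylation.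

**Compound list**

1 | 2,4,6-trihydroxybenzaldehyde | O=Cc1c(O)cc(O)cc1O | starting material
2 | 4-hydroxybenzyl alcohol | OCc1ccc(O)cc1 | starting material
3 | 2,4,6-trihydroxy-3-(4-hydroxybenzyl)benzaldehyde (not isolated) | O=Cc1c(O)cc(O)c(Cc2ccc(O)cc2)c1O | intermediate
4 | 2,4,6-trihydroxy-3,5-bis(4-hydroxybenzyl)benzaldehyde | O=Cc1c(O)c(Cc2ccc(O)cc2)c(O)c(Cc2ccc(O)cc2)c1O | intermediate
5 | 4,6-bis(benzyloxy)-3,5-bis[4-(benzyloxy)benzyl]-2-hydroxybenzaldehyde | O=Cc1c(O)c(Cc2ccc(OCc3ccccc3)cc2)c(OCc2ccccc2)c(Cc2ccc(OCc3ccccc3)cc2)c1OCc1ccccc1 | intermediate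
6 | 4-benzyloxybenzaldehyde | O=Cc1ccc(OCc2ccccc2)cc1 | starting material
7 | malonic acid | OC(=O)CC(=O)O | starting material
8 | 2-[4-(benzyloxy)benzylidene]malonic acid (not isolated) | OC(=O)C(=Cc1ccc(OCc2ccccc2)cc1)C(=O)O | intermediate
9 | (E)-4-benzyloxycinnamic acid | OC(=O)/C=C/c1ccc(OCc2ccccc2)cc1 | intermediate
10 | (E)-1-(benzyloxy)-4-(2-bromovinyl)benzene | Br/C=C/c1ccc(OCc2ccccc2)cc1 | intermediate
11 | (E)-2-[4-(benzyloxy)phenyl]vinyl acetate | CC(=O)O/C=C/c1ccc(OCc2ccccc2)cc1 | intermediate
12 | trimethyl orthoformate | COC(OC)OC | starting material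
13 | dimethyl acetal of 5 (not isolated) | COC(OC)c1c(O)c(Cc2ccc(OCc3ccccc3)cc2)c(OCc2ccccc2)c(Cc2ccc(OCc3ccccc3)cc2)c1OCc1ccccc1 | intermediate
14 | 3,5-bis(benzyloxy)-2,4-bis[4-(benzyloxy)benzyl]-6-(methoxymethylene)cyclohexa-2,4-dien-1-one (not isolated) | COC=C1C(=O)C(Cc2ccc(OCc3ccccc3)cc2)=C(OCc2ccccc2)C(Cc2ccc(OCc3ccccc3)cc2)=C1OCc1ccccc1 | intermediate
15 | (2R,3S)-5,7-bis(benzyloxy)-6,8-bis[4-(benzyloxy)benzyl]-2-[4-(benzyloxy)phenyl]-4-methoxychroman-3-yl acetate, 2,3-trans, C4 epimers | COC1c2c(OCc3ccccc3)c(Cc3ccc(OCc4ccccc4)cc3)c(OCc3ccccc3)c(Cc3ccc(OCc4ccccc4)cc3)c2O[C@H](c2ccc(OCc3ccccc3)cc2)[C@H]1OC(C)=O | intermediate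
16 | (2R,3S)-5,7-bis(benzyloxy)-6,8-bis[4-(benzyloxy)benzyl]-2-[4-(benzyloxy)phenyl]-4-methoxychroman-3-ol, C4 epimers | COC1c2c(OCc3ccccc3)c(Cc3ccc(OCc4ccccc4)cc3)c(OCc3ccccc3)c(Cc3ccc(OCc4ccccc4)cc3)c2O[C@H](c2ccc(OCc3ccccc3)cc2)[C@H]1O | intermediate
17 | (2R,3S)-3,5,7-tris(benzyloxy)-6,8-bis[4-(benzyloxy)benzyl]-2-[4-(benzyloxy)phenyl]-4-methoxychroman, C4 epimers | COC1c2c(OCc3ccccc3)c(Cc3ccc(OCc4ccccc4)cc3)c(OCc3ccccc3)c(Cc3ccc(OCc4ccccc4)cc3)c2O[C@H](c2ccc(OCc3ccccc3)cc2)[C@H]1OCc1ccccc1 | intermediate
18 | (2R,3S)-3,5,7-tris(benzyloxy)-6,8-bis[4-(benzyloxy)benzyl]-2-[4-(benzyloxy)phenyl]chroman-4-ol, C4 epimers | OC1c2c(OCc3ccccc3)c(Cc3ccc(OCc4ccccc4)cc3)c(OCc3ccccc3)c(Cc3ccc(OCc4ccccc4)cc3)c2O[C@H](c2ccc(OCc3ccccc3)cc2)[C@H]1OCc1ccccc1 | intermediate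
19 | (2R,3R)-3,5,7-tris(benzyloxy)-6,8-bis[4-(benzyloxy)benzyl]-2-[4-(benzyloxy)phenyl]chroman-4-one | O=C1c2c(OCc3ccccc3)c(Cc3ccc(OCc4ccccc4)cc3)c(OCc3ccccc3)c(Cc3ccc(OCc4ccccc4)cc3)c2O[C@H](c2ccc(OCc3ccccc3)cc2)[C@H]1OCc1ccccc1 | intermediate
20 | gericudranin D, (2R,3R)-3,5,7-trihydroxy-6,8-bis(4-hydroxybenzyl)-2-(4-hydroxyphenyl)chroman-4-one | O=C1c2c(O)c(Cc3ccc(O)cc3)c(O)c(Cc3ccc(O)cc3)c2O[C@H](c2ccc(O)cc2)[C@H]1O | target

**Step count**

Total steps: 11. Longest linear sequence: 9 steps (steps 3, 4, 5, 6, 7, 8, 9, 10, 11, from 6). The ring A branch (steps 1, 2, then 6–11) is 8 steps.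

**Steps most likely to fail**

1. Step 6. The cycloaddition may be slow, because the quinone methide is strongly stabilised and hindered at C4 by the peri benzyloxy group and the acetoxy-bearing alkene carbon is only a moderate nucleophile. The enol ester may be lost by acid methanolysis, regiocontrol may erode, or the chiral anion may discriminate the faces poorly. Fallback (known chemistry): it sets out from 5, with 10 as the source of the C2–C3–aryl unit, and rejoins the route at 20. The chelated phenol of 5 is protected (MOMCl, i-Pr2NEt, CH2Cl2) to give 4,6-bis(benzyloxy)-3,5-bis[4-(benzyloxy)benzyl]-2-(methoxymethoxy)benzaldehyde F1. Bromide 10 is lithiated (t-BuLi, THF, −78 °C) and added to F1 to give the racemic allylic alcohol (E)-1-aryl-3-[4-(benzyloxy)phenyl]prop-2-en-1-ol F2, which MnO2 in CH2Cl2 oxidises to the 2'-methoxymethoxy chalcone F3. Juliá–Colonna epoxidation (poly-L-leucine, urea–H2O2, DBU, THF) should give the (αR,βS)-chalcone epoxide F4. HCl in MeOH/THF removes the methoxymethyl group, and the freed phenol opens the epoxide 6-endo at the benzylic carbon with inversion to give the (2R,3R)-dihydroflavonol pentabenzyl ether F5. Hydrogenolysis of F5 (H2, Pd(OH)2/C) gives 20.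

2. Step 1. The para-hydroxybenzyl cation may self-condense with 2 to oligomers, may alkylate oxygen or the newly attached phenol rings, or the second C-benzylation may stall. Fallback: it sets out from 1 and rejoins at 5. The phloroglucinolate of 1 is C-alkylated under basic conditions (aqueous KOH/MeOH, 0 °C → rt) with 4-(benzyloxy)benzyl chloride (2.0 equiv) to give 3,5-bis[4-(benzyloxy)benzyl]-2,4,6-trihydroxybenzaldehyde F6. Partial O-benzylation of the 4- and 6-hydroxyls of F6 (BnBr 2.05 equiv, K2CO3, DMF), again sparing the chelated phenol, gives 5.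

3. Step 9. The C4 cation may lose the C3 proton to give a flav-3-ene enol ether, the exchange with water may stay incomplete, or the cation may be captured by an aromatic ring. Fallback: it sets out from 17 and rejoins at 19, by-passing 18. DDQ (1.1 equiv) in CH2Cl2/pH 7 buffer at 0 °C abstracts hydride from C4–H; water adds to the methoxy-substituted benzylic cation to give the C4 methyl hemiketal F7 (not isolated), which loses methanol to give 19. Reagent stoichiometry and low temperature are to keep the C6 and C8 methylenes, which are twisted out of conjugation with ring A, from being oxidised.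

**Further compounds**

F1 | step 6 | 4,6-bis(benzyloxy)-3,5-bis[4-(benzyloxy)benzyl]-2-(methoxymethoxy)benzaldehyde | O=Cc1c(OCOC)c(Cc2ccc(OCc3ccccc3)cc2)c(OCc2ccccc2)c(Cc2ccc(OCc3ccccc3)cc2)c1OCc1ccccc1
F2 | step 6 | racemic (E)-1-{4,6-bis(benzyloxy)-3,5-bis[4-(benzyloxy)benzyl]-2-(methoxymethoxy)phenyl}-3-[4-(benzyloxy)phenyl]prop-2-en-1-ol | OC(/C=C/c1ccc(OCc2ccccc2)cc1)c1c(OCOC)c(Cc2ccc(OCc3ccccc3)cc2)c(OCc2ccccc2)c(Cc2ccc(OCc3ccccc3)cc2)c1OCc1ccccc1
F3 | step 6 | (E)-1-{4,6-bis(benzyloxy)-3,5-bis[4-(benzyloxy)benzyl]-2-(methoxymethoxy)phenyl}-3-[4-(benzyloxy)phenyl]prop-2-en-1-one | O=C(/C=C/c1ccc(OCc2ccccc2)cc1)c1c(OCOC)c(Cc2ccc(OCc3ccccc3)cc2)c(OCc2ccccc2)c(Cc2ccc(OCc3ccccc3)cc2)c1OCc1ccccc1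
F4 | step 6 | (αR,βS)-epoxide of chalcone F3 | O=C([C@@H]1O[C@H]1c2ccc(OCc3ccccc3)cc2)c1c(OCOC)c(Cc2ccc(OCc3ccccc3)cc2)c(OCc2ccccc2)c(Cc2ccc(OCc3ccccc3)cc2)c1OCc1ccccc1
F5 | step 6 | (2R,3R)-5,7-bis(benzyloxy)-6,8-bis[4-(benzyloxy)benzyl]-2-[4-(benzyloxy)phenyl]-3-hydroxychroman-4-one | O=C1c2c(OCc3ccccc3)c(Cc3ccc(OCc4ccccc4)cc3)c(OCc3ccccc3)c(Cc3ccc(OCc4ccccc4)cc3)c2O[C@H](c2ccc(OCc3ccccc3)cc2)[C@H]1O
F6 | step 1 | 3,5-bis[4-(benzyloxy)benzyl]-2,4,6-trihydroxybenzaldehyde | O=Cc1c(O)c(Cc2ccc(OCc3ccccc3)cc2)c(O)c(Cc2ccc(OCc3ccccc3)cc2)c1O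
F7 | step 9 | C4 methyl hemiketal of 19, (2R,3R)-3,5,7-tris(benzyloxy)-6,8-bis[4-(benzyloxy)benzyl]-2-[4-(benzyloxy)phenyl]-4-methoxychroman-4-ol (not isolated) | COC1(O)c2c(OCc3ccccc3)c(Cc3ccc(OCc4ccccc4)cc3)c(OCc3ccccc3)c(Cc3ccc(OCc4ccccc4)cc3)c2O[C@H](c2ccc(OCc3ccccc3)cc2)[C@H]1OCc1ccccc1
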